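**The questions.** 3 questions stand on this flask: two powers of the first rate, and the share of E left in amber.

- the power of [X] that the first rate follows, about the charge of the teal run; measure it at two percent of E made into Q
- the power of [E] that the first rate follows, about the charge of the teal run; measure it at two percent of E made into Q (one fixed amount of Q, the same in the runs compared)
- E in the amber run at 4.1 h, as a share of the E charged

| flask | E | X | Q | time |
|---|---|---|---|---|
| teal | 0.500 M | 0.0500 M |  |  |
| blue | 0.500 M | 0.0500 M | 0.250 M |  |
| ochre | 0.500 M | 0.0250 M |  |  |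
| grey | 0.750 M | 0.0500 M |  |  |
| amber | 1.50 M | 0.0250 M |  | 4.1 h |

- teal run (time / h: [E] / M): 0.16: 0.486; 0.26: 0.479; 0.41: 0.465; 0.65: 0.442; 1.0: 0.407; 1.6: 0.344; 2.6: 0.247; 4.1: 0.138
- blue run (time / h: [E] / M): 0.16: 0.465; 0.26: 0.462; 0.41: 0.418; 0.65: 0.379; 1.0: 0.330; 1.6: 0.247; 2.6: 0.125; 4.1: 0.046
- ochre run (time / h: [E] / M): 0.16: 0.499; 0.26: 0.488; 0.41: 0.476; 0.65: 0.464; 1.0: 0.433; 1.6: 0.392; 2.6: 0.316; 4.1: 0.199
- grey run (time / h: [E] / M): 0.16: 0.725; 0.26: 0.724; 0.41: 0.706; 0.65: 0.657; 1.0: 0.602; 1.6: 0.494; 2.6: 0.332; 4.1: 0.122

(readings scatter by 0.005 M)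

- Overall: E -> Q, with X as catalyst.
- Constant volume, constant temperature.
- Bound and free are read together.
- An order is taken over about fifteen percent of the charge, up and down.

**The fork.** Blue, charged with Q, loses E faster than teal, so a molecule of E has two ways to turn. Its chance per hour is taken as a + b[Q], where a needs no Q and b is the way through Q (autocatalysis). Over the first hour, ln(charge/[E]) per hour reads 0.206 h⁻¹ in teal at a mean Q of 0.0465 M, and 0.416 h⁻¹ in blue at 0.335 M. So b reads 0.727 L mol⁻¹ h⁻¹, a reads 0.172 h⁻¹ in teal, and the same reckoning gives 0.120 h⁻¹ in ochre. The quantity to carry is Q* = a/b, 0.237 M at teal's X and 0.164 M at ochre's: the amount of Q at which a molecule of E stands at even odds between the two ways.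

**Two extremes.** Amber has ochre's X, so this reckoning lends it ochre's a, assuming that a holds at amber's larger charge T. With the Q way shut, E/T = e^(−at) gives 61.3 % at 4.1 h. With Q equal to T from the start, E/T = e^(−bTt) gives 1.14 %. Amber's Q* is 11.0 % of its charge, smaller than T, so the odds turn early and amber should lie towards the second extreme. Integrating with λ = b(Q* + T) gives E/T = (1 + T/Q*)/(T/Q* + e^(λt)), which is 6.67 %.

**The powers.** The chance a + b[Q] holds no E, so the power of [E] should be near one. The two values of a give a power of X of 0.525, but that spans a factor of two, while the power asked is local to teal and may differ.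

**The result.** The forecast says 0.5, 0.95 and 9 %, higher on amber than this reckoning, expecting that “saturation at high concentration would slow amber further”.

    X + E ⇌ XE, settled at all times (0.2360 L mol⁻¹)
    XE + X → Q + 2 X (174.2 L mol⁻¹ h⁻¹)
    E + Q → 2 Q (0.7668 L mol⁻¹ h⁻¹)
    E → Q (0.08928 h⁻¹)

The flask gives 6.64 % of E left in amber, with powers of 0.92 in [E] and 0.91 in [X]. Ochre ran at 0.66 of teal's rate where the same amount of Q had been made, a ratio across the factor of two in X. Grey has teal's X, so this reckoning lends it Q* = 0.237 M. The time for the Q made to reach half of the charge, ln(2 + T/Q*)/λ, comes to 2.29 h, and grey reached that point at 2.30 h.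

Readings and results are calculated on assumed constants; noise was put on by code.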